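**Retrosynthetic overview**
- The target is the desilylated form of a C10‑silyl ether whose C6–OOH bond comes from SN2 perhydrolysis (inversion) of an (R)‑allylic mesylate.
- The aryl allyl ether comes from Mitsunobu coupling of bought 4‑hydroxy‑5‑methylcoumarin with a primary allylic alcohol.
- The C3–CH2O bond is made by a light‑driven nickel decarboxylative coupling of a (Z)‑vinyl iodide with a silyloxyacetic acid (key step, new).
- The (Z)‑vinyl iodide comes from a propargylic alcohol by hydroxyl‑directed trans‑hydroalumination/iodination; the alkyne comes from a butyrolactone (reduction, Ohira–Bestmann, formaldehyde).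
- The isopropenyl carbinol stereocentre is bought as (R)‑5‑oxotetrahydrofuran‑2‑carboxylic acid (from D‑glutamic acid). No ring is formed: the coumarin is bought intact and the lactone is opened.

Assumption: the SMILES is read as (S) at the hydroperoxide carbon and (Z) at the trisubstituted alkene, and compounds 1, 11 and 13 are taken as catalogue items.

**Step 1**
Reactants: 1 (R)-5-oxotetrahydrofuran-2-carboxylic acid
Product: 3 (R)-5-acetyldihydrofuran-2(3H)-one, via acid chloride 2 (not isolated)
Conditions: (COCl)2, DMF (cat.), CH2Cl2, 0 °C to rt; concentrate; Me2CuLi, Et2O, −78 °C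
Reagents that add atoms: lithium dimethylcuprate, [Li+].C[Cu-]C; oxalyl chloride, O=C(Cl)C(=O)Cl (its chlorine stays only in intermediate 2)
Why: Base‑free acid chloride formation followed by Gilman cuprate acylation stops at the methyl ketone and leaves the lactone alone; the bought stereocentre is not touched.

**Step 2**
Reactants: 3 (R)-5-acetyldihydrofuran-2(3H)-one
Product: 4 (R)-5-(prop-1-en-2-yl)dihydrofuran-2(3H)-one
Conditions: Tebbe reagent Cp2Ti(μ-Cl)(μ-CH2)AlMe2 (1.05 equiv), pyridine (cat.), THF/toluene, −40 to 0 °C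
Reagents that add atoms: Tebbe reagent, C=[Ti](C1C=CC=C1)C1C=CC=C1.C[Al](C)Cl
Why: Tebbe methylenation is non‑basic and much faster on a ketone than on a lactone at low temperature, so the α‑acyloxy stereocentre is not epimerised.

**Step 3**
Reactants: 4 (R)-5-(prop-1-en-2-yl)dihydrofuran-2(3H)-one
Product: 6 (R)-2-methylhept-1-en-6-yn-3-ol, via lactol 5 (not isolated)
Conditions: i-Bu2AlH (1.05 equiv), CH2Cl2, −78 °C; then MeOH, K2CO3, dimethyl (1-diazo-2-oxopropyl)phosphonate, −78 °C to rt
Reagents that add atoms: dimethyl (1-diazo-2-oxopropyl)phosphonate, CC(=O)C(=[N+]=[N-])P(=O)(OC)OC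
Why: Partial lactone reduction gives the lactol, whose open hydroxy‑aldehyde form undergoes Seyferth–Gilbert homologation with the Ohira–Bestmann reagent to the terminal alkyne; the C–O bond of the stereocentre is unchanged.

**Step 4**
Reactants: 6 (R)-2-methylhept-1-en-6-yn-3-ol
Product: 8 (R)-7-methyloct-7-en-2-yne-1,6-diol, via dilithium acetylide 7 (not isolated)
Conditions: n-BuLi (2.1 equiv), THF, −78 °C; (CH2O)n, −78 °C to rt; H2O
Reagents that add atoms: paraformaldehyde (formaldehyde), C=O
Why: Double deprotonation then 1,2‑addition of the lithium acetylide to formaldehyde (acetylide hydroxymethylation) installs C1 as a propargylic alcohol.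

**Step 5**
Reactants: 8 (R)-7-methyloct-7-en-2-yne-1,6-diol
Product: 10 (2Z,6R)-3-iodo-7-methylocta-2,7-diene-1,6-diol, via vinylalanate 9 (not isolated)
Conditions: NaAlH2(OCH2CH2OMe)2 (Red-Al, 3 equiv), THF, 0 °C to rt; then I2, −78 °C
Reagents that add atoms: iodine, II
Why: Hydroxyl‑directed trans‑hydroalumination of the propargylic alcohol puts aluminium on the distal alkyne carbon cis to CH2O, and iodinolysis with retention gives the (Z)‑3‑iodoallylic alcohol; this fixes the alkene geometry.

**Step 6**
Reactants: 10 (2Z,6R)-3-iodo-7-methylocta-2,7-diene-1,6-diol; 11 2-[(tert-butyldimethylsilyl)oxy]acetic acid (1.5 equiv)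
Product: 12 (2Z,6R)-3-{[(tert-butyldimethylsilyl)oxy]methyl}-7-methylocta-2,7-diene-1,6-diol
Conditions: 4CzIPN (2 mol%), NiCl2·glyme (10 mol%), 4,4′-di-tert-butyl-2,2′-bipyridine (15 mol%), Cs2CO3 (1.5 equiv), DMF, blue LEDs (450 nm), 25 °C
Reagents that add atoms: none
Why: Proposed new method: metallaphotoredox decarboxylative hydroxymethylation of an unprotected (Z)‑γ‑iodoallylic diol with an O‑silyl glycolic acid, in which excited 4CzIPN oxidises the caesium carboxylate, loss of CO2 gives the nucleophilic silyloxymethyl radical, zerovalent nickel inserts into the C–I bond with retention, the divalent vinylnickel captures the radical and the trivalent nickel reductively eliminates the C(sp2)–C(sp3) bond with the alkene geometry intact while the free hydroxyls are spectators; the closest known reaction type is the nickel/photoredox decarboxylative vinylation of α‑oxy and α‑amino acids with vinyl halides.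

**Step 7**
Reactants: 12 (2Z,6R)-3-{[(tert-butyldimethylsilyl)oxy]methyl}-7-methylocta-2,7-diene-1,6-diol; 13 4-hydroxy-5-methyl-2H-chromen-2-one
Product: 14 4-{[(2Z,6R)-3-{[(tert-butyldimethylsilyl)oxy]methyl}-6-hydroxy-7-methylocta-2,7-dien-1-yl]oxy}-5-methyl-2H-chromen-2-one
Conditions: PPh3 (1.05 equiv), DIAD (1.05 equiv), THF, 0 °C
Reagents that add atoms: none
Why: Mitsunobu etherification, in which the acidic 4‑hydroxycoumarin (pKa about 4) is O‑alkylated by the alkoxyphosphonium of the primary allylic alcohol, which forms much faster than that of the hindered secondary alcohol.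

**Step 8**
Reactants: 14 4-{[(2Z,6R)-3-{[(tert-butyldimethylsilyl)oxy]methyl}-6-hydroxy-7-methylocta-2,7-dien-1-yl]oxy}-5-methyl-2H-chromen-2-one
Product: 16 4-{[(2Z,6S)-3-{[(tert-butyldimethylsilyl)oxy]methyl}-6-hydroperoxy-7-methylocta-2,7-dien-1-yl]oxy}-5-methyl-2H-chromen-2-one, via mesylate 15 (not isolated)
Conditions: MsCl, Et3N, THF, −40 °C; then H2O2 (50% aq., 30 equiv), KOH (1.5 equiv), MeOH, −40 to −10 °C
Reagents that add atoms: hydrogen peroxide, OO; methanesulfonyl chloride, CS(=O)(=O)Cl (its atoms stay only in intermediate 15)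
Why: SN2 perhydrolysis of a sulfonate (Williams–Mosher type), in which the weakly basic hydroperoxide anion displaces the allylic mesylate with inversion so that the bought (R)‑carbinol becomes the (S)‑hydroperoxide, and the large excess of H2O2 prevents a second alkylation.

**Step 9**
Reactants: 16 4-{[(2Z,6S)-3-{[(tert-butyldimethylsilyl)oxy]methyl}-6-hydroperoxy-7-methylocta-2,7-dien-1-yl]oxy}-5-methyl-2H-chromen-2-one
Product: 17 4-{[(2Z,6S)-6-hydroperoxy-3-(hydroxymethyl)-7-methylocta-2,7-dien-1-yl]oxy}-5-methyl-2H-chromen-2-one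
Conditions: HF·pyridine, THF/pyridine, 0 °C
Reagents that add atoms: none
Why: Fluoride‑mediated desilylation of the primary silyl ether under mildly acidic conditions that the allylic hydroperoxide, the allyl aryl ether and the coumarin tolerate; the stereocentre is not involved.

**Compound list**
1 | (R)-5-oxotetrahydrofuran-2-carboxylic acid | OC(=O)[C@H]1CCC(=O)O1 | starting material
2 | (R)-5-oxotetrahydrofuran-2-carbonyl chloride | ClC(=O)[C@H]1CCC(=O)O1 | intermediate
3 | (R)-5-acetyldihydrofuran-2(3H)-one | CC(=O)[C@H]1CCC(=O)O1 | intermediate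
4 | (R)-5-(prop-1-en-2-yl)dihydrofuran-2(3H)-one | C=C(C)[C@H]1CCC(=O)O1 | intermediate
5 | (5R)-5-(prop-1-en-2-yl)tetrahydrofuran-2-ol (lactol, anomer mixture) | C=C(C)[C@H]1CCC(O)O1 | intermediate
6 | (R)-2-methylhept-1-en-6-yn-3-ol | C=C(C)[C@@H](CCC#C)O | intermediate
7 | dilithium acetylide‑alkoxide of 6 | C=C(C)[C@@H](CCC#C[Li])O[Li] | intermediate
8 | (R)-7-methyloct-7-en-2-yne-1,6-diol | C=C(C)[C@@H](CCC#CCO)O | intermediate
9 | cyclic sodium alkoxy(vinyl)alanate of 8 (aluminium on C3, cis to C1; drawn as the disodium salt) | [Na+].[Na+].C=C(C)[C@@H](CC/C1=C/CO[Al-]1(OCCOC)OCCOC)[O-] | intermediate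
10 | (2Z,6R)-3-iodo-7-methylocta-2,7-diene-1,6-diol | C=C(C)[C@@H](CC/C(I)=C/CO)O | intermediate
11 | 2-[(tert-butyldimethylsilyl)oxy]acetic acid | CC(C)(C)[Si](C)(C)OCC(=O)O | starting material
12 | (2Z,6R)-3-{[(tert-butyldimethylsilyl)oxy]methyl}-7-methylocta-2,7-diene-1,6-diol | C=C(C)[C@@H](CC/C(=C/CO)CO[Si](C)(C)C(C)(C)C)O | intermediate
13 | 4-hydroxy-5-methyl-2H-chromen-2-one | Cc1cccc2oc(=O)cc(O)c12 | starting material
14 | 4-{[(2Z,6R)-3-{[(tert-butyldimethylsilyl)oxy]methyl}-6-hydroxy-7-methylocta-2,7-dien-1-yl]oxy}-5-methyl-2H-chromen-2-one | C=C(C)[C@@H](CC/C(=C/COc1cc(=O)oc2cccc(C)c12)CO[Si](C)(C)C(C)(C)C)O | intermediate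
15 | (6R)-methanesulfonate of 14 | C=C(C)[C@@H](CC/C(=C/COc1cc(=O)oc2cccc(C)c12)CO[Si](C)(C)C(C)(C)C)OS(C)(=O)=O | intermediate
16 | 4-{[(2Z,6S)-3-{[(tert-butyldimethylsilyl)oxy]methyl}-6-hydroperoxy-7-methylocta-2,7-dien-1-yl]oxy}-5-methyl-2H-chromen-2-one | C=C(C)[C@H](CC/C(=C/COc1cc(=O)oc2cccc(C)c12)CO[Si](C)(C)C(C)(C)C)OO | intermediate
17 | 4-{[(2Z,6S)-6-hydroperoxy-3-(hydroxymethyl)-7-methylocta-2,7-dien-1-yl]oxy}-5-methyl-2H-chromen-2-one (CNP0171309.1) | C=C(C)[C@H](CC/C(=C/COc1cc(=O)oc2cccc(C)c12)CO)OO | target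

**Step count**
Total steps: 9. Longest linear sequence: 9 (from 1; compounds 11 and 13 are bought).

**Three steps most likely to fail**

Step 6 (the proposed new coupling). The risks are protodeiodination, nickel‑mediated C–O coupling with the free allylic hydroxyl, and slow oxidation of the silyloxyacetate. The fallback uses known chemistry, sets out from 10 and comes back at 14. Mitsunobu etherification of 10 with 13 (PPh3, DIAD, THF, 0 °C) gives the iodo ether F1. Nozaki–Hiyama–Kishi hydroxymethylation of F1 with paraformaldehyde (CrCl2 as the divalent chromium reductant, NiCl2 cat., DMF, rt) gives the diol ether F2 with retention of alkene geometry. Selective silylation of the primary hydroxyl (TBSCl, imidazole, CH2Cl2, −20 °C) then gives 14.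

Step 7. The coumarin is ambident, so alkylation at the lactone oxygen (2‑alkoxychromone) or at C3 can compete, and the peri methyl makes this worse. The fallback sets out from 13 and 12 and comes back at 14. Compound 13 with POCl3 (90 °C) gives 4-chloro-5-methyl-2H-chromen-2-one F3. The monosodium alkoxide of 12 (NaH 1.0 equiv, THF, 0 °C) then undergoes addition–elimination at C4 of F3 to give 14, which fixes the site of ether formation.

Step 8. The allylic mesylate can ionise or be attacked SN2′ (loss of ee, primary hydroperoxide), and the coumarin and the secondary hydroperoxide are base‑sensitive. The fallback sets out from 14 and comes back at 17. Mesylate 15 is made as before but displaced in DMF at 0 °C by premixed caesium 2-methoxyprop-2-yl peroxide (from 2-methoxyprop-2-yl hydroperoxide, COC(C)(C)OO, and CsOH·H2O; a protected peroxide synthon, with no excess hydroxide or hydrogen peroxide) to give the perketal F4. The free hydroperoxide and the primary alcohol are released afterwards under mild acid (AcOH/THF/H2O, rt; the silyl ether is cleaved in the same pot) to give 17.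

**Further compounds**
F1 | step 6 | 4-{[(2Z,6R)-6-hydroxy-3-iodo-7-methylocta-2,7-dien-1-yl]oxy}-5-methyl-2H-chromen-2-one | C=C(C)[C@@H](CC/C(I)=C/COc1cc(=O)oc2cccc(C)c12)O
F2 | step 6 | 4-{[(2Z,6R)-6-hydroxy-3-(hydroxymethyl)-7-methylocta-2,7-dien-1-yl]oxy}-5-methyl-2H-chromen-2-one | C=C(C)[C@@H](CC/C(=C/COc1cc(=O)oc2cccc(C)c12)CO)O
F3 | step 7 | 4-chloro-5-methyl-2H-chromen-2-one | Cc1cccc2oc(=O)cc(Cl)c12
F4 | step 8 | 4-{[(2Z,6S)-3-{[(tert-butyldimethylsilyl)oxy]methyl}-6-[(2-methoxypropan-2-yl)peroxy]-7-methylocta-2,7-dien-1-yl]oxy}-5-methyl-2H-chromen-2-one | C=C(C)[C@H](CC/C(=C/COc1cc(=O)oc2cccc(C)c12)CO[Si](C)(C)C(C)(C)C)OOC(C)(C)OC
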